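The ash run opens with 13.2 mM of target at 0.11 h, and the birch and cedar runs, opened the same way, show how that pace depends on the charge.

| flask | substrate | partner | time |
|---|---|---|---|
| ash | 150 mM | 165 mM |  |
| cedar | 75.0 mM | 90.0 mM |  |
| birch | 150 mM | 330 mM |  |
| maple | 150 mM | 1100 mM | 3.2 h |

| run | time / h | [target] / mM |
|---|---|---|
| ash run | 0.11 | 13.2 |
| ash run | 0.35 | 32.8 |
| ash run | 0.67 | 47.6 |
| ash run | 1.1 | 58.5 |
| ash run | 1.5 | 64.8 |
| ash run | 2.0 | 68.1 |
| ash run | 2.6 | 69.9 |
| ash run | 3.2 | 71.3 |
| cedar run | 0.11 | 3.9 |
| cedar run | 0.35 | 8.9 |
| cedar run | 0.67 | 15.9 |
| cedar run | 1.1 | 20.6 |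
| cedar run | 1.5 | 22.9 |
| cedar run | 2.0 | 24.3 |
| cedar run | 2.6 | 26.5 |
| cedar run | 3.2 | 27.3 |
| birch run | 0.11 | 25.2 |
| birch run | 0.35 | 58.0 |
| birch run | 0.67 | 80.9 |
| birch run | 1.1 | 96.4 |
| birch run | 1.5 | 103.9 |
| birch run | 2.0 | 108.9 |
| birch run | 2.6 | 112.2 |
| birch run | 3.2 | 113.8 |

(scatter of a reading: 0.4 mM)

- Overall: substrate + partner -> target.
- Constant volume, constant temperature.
- "The second partner" is partner.
- An order is taken over about fifteen percent of the charge, up and down.

1. reaction order in [substrate] at the outset, round the charge of the ash run, defined at two percent of the substrate turned into target (one fixed amount of target, the same in the runs compared)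
2. reaction order in [partner] at the outset, round the charge of the ash run, defined at two percent of the substrate turned into target
3. target in the maple run at 3.2 h, as a share of the substrate charged

We freeze one quantity, the opening coefficient κ, which is the first reading's rate per unit of c(substrate) and per unit of c(partner) at the charge:

κ = 13.2 mM / (0.11 h × 150 mM × 165 mM) = 4.85 M⁻¹ h⁻¹

It is worth freezing only if both orders are near one, so we reckon them in two ways.

The first way compares the first readings. Birch against ash gives the partner order, and cedar against ash, with that order taken out, gives the substrate order: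

partner order = 0.933
substrate order = 0.943

The scatter on cedar's small first reading puts about 0.148 on the substrate order.

The second way compares the times to a quarter of the substrate charged, interpolated between readings: 0.452 h in the ash run and 0.931 h in the cedar run. These give a substrate order of 1.23, so the two ways part.

To see which one cheats, we ask how long frozen κ needs to bring the ash run to its last reading:

θ = ln[(165 mM − 71.3 mM) 150 mM / ((150 mM − 71.3 mM) 165 mM)] / (κ × 0.0150 M) = 1.09 h

That is less than the 3.2 h the ash run actually took, so the coefficient fades within hours. Cedar's quarter takes twice as long as ash's, so the second way counts that fade as slowness in the cedar run. We keep the first way.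

For the maple run we reckon as if pseudo-first-order, with c(partner) held at 0.950 M, its charge less the substrate charged; that value is an assumption of our reckoning and not a measured state of the maple run. If maple has ash's θ, our reckoning gives 99.3%.

The forecast, reckoned separately, gives 0.9 for substrate, 1 for partner and 99.2% for maple, and on substrate it reads “Cedar's slightly higher k hints at mild saturation in substrate”.

The flask gives 1.0 for substrate, 1.0 for partner and 97.8% for maple.

    substrate ⇌ intermediate, settled at all times (0.9990)
    intermediate + partner → target (11.09 M⁻¹ h⁻¹)
    partner → lost reagent (0.6336 h⁻¹)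
    2 substrate → homo dimer (3.251 M⁻¹ h⁻¹)

The conversion of partner into lost reagent makes next to no difference to the maple figure. On maple's charge, κ gives an opening pace of 800 mM h⁻¹. On cedar's charge it gives 32.7 mM h⁻¹, and the cedar rate stood at 32 mM h⁻¹ where an amount equal to two percent of ash's substrate had turned.

The data are calculated from invented constants, noise included.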